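Late in a run, you guessed, over-reaction product overtakes target, as it did in dusk. I reckoned otherwise for your flask.

the same everywhere: free catalyst 24 mM

| charge | substrate | partner | remark | time |
|---|---|---|---|---|
| dusk | 0.20 M | 0.40 M | run made earlier |  |
| dawn | 0.80 M | 0.40 M | run made earlier |  |
| flask | 0.40 M | 0.400 M |  | 15 d |

| run | time / d | target / % | over-reaction product / % | substrate / % |
|---|---|---|---|---|
| dusk | 1.25 | 55.7 | 43.5 | 0.6 |
| dusk | 3.00 | 35.0 | 66.3 | 0 |
| dusk | 6.00 | 19.3 | 80.0 | 0.4 |
| dusk | 15.0 | 8.5 | 91.7 | 0.4 |
| dawn | 2.08 | 44.1 | 3.5 | 30.2 |
| dawn | 5.00 | 43.9 | 2.3 | 20.9 |
| dawn | 10.0 | 44.7 | 3.2 | 13.4 |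
| dawn | 15.0 | 45.1 | 1.9 | 9.7 |

(standard deviation of a reading: 0.5 percentage points)

* ratio of target to over-reaction product at 50 min
* ratio of target to over-reaction product at 15 h
* ratio of target to over-reaction product at 15 d
* which of target and over-reaction product there is more of at 15 d



I read the runs as charging one partner per target and two per over-reaction product. At 15.0 d, dawn's target plus twice its over-reaction product came to 0.391 M, against 0.40 M of partner charged, and its target readings stayed between 43.9% and 45.1%. So I took the partner shortfall: the partner missing for taking the whole substrate charge through to over-reaction product.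

shortfall = twice the substrate − partner = 0.400 M

Dusk's shortfall was 0 M, and its target fell to 8.5%. Your flask's shortfall is larger than dusk's, so I expected partner to be the limiting reagent and some target to survive.

For the ratio, dusk's falling target gave a loss constant of 3.63 /M/d. Its substrate reading of 0.6%, against a scatter of 0.5 percentage points, gave a rough feed constant of 4.09 /d. With equal charges, and leaving out the loss's effect on partner and target, I got a rough estimate:

over-reaction product ≈ loss × substrate² / (twice feed) = 0.0709 M

ratio at the stop = partner / over-reaction product − 2 ≈ 3.64

So I committed to target ahead at 15 d, by about that ratio.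

The forecast gave 42, 4 and 2.7 at the three times, the last below my estimate, with target ahead, reading in dawn that “target then stays flat”.

The flask gave 50.9, 6.62 and 6.69, with target ahead, the last above my estimate. Partner stood at 0% at 15.0 d, and ten times as long left the ratio where it stood.

    substrate + free catalyst ⇌ free catalyst + open intermediate (K = 8.46, k = 0.108 /M/min)
    free catalyst + open intermediate ⇌ catalyst intermediate (K = 130 /M, k = 6.96 /M/min)
    partner + catalyst intermediate → free catalyst + target (k = 1.01 /M/min)
    partner + target → over-reaction product (k = 0.00241 /M/min)

Target plus twice the unfinished substrate, counted as substrate, open intermediate and catalyst intermediate, came to 0.400 M, which is the shortfall.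

With 1.6 M of partner in a neighbour flask, otherwise like yours, the shortfall turns into a surplus of 0.800 M, or 50.0% of its charge. The computed neighbour flask held 50.0% of its partner at 15.0 d, with over-reaction product at 100% and target at 0%.

The readings stem from a simulated flask with constants of no real substance; the scatter is artificial.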